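**Strategy**

Everything rests on disconnecting the two neighbouring substituents on ring B, the C2' hydroxyl and the C3' carboxyl carbon wedged between the C1' ester carbonyl and the C4' methoxy group, back to a C2'–C3' aryne of the intact depside. Generating that aryne with fluoride in DMF forges the C2'–O and C3'–CHO bonds in a single operation, the C4' methoxy group directing oxygen to C2'. The precursor is the complete depside bearing a C3' trimethylsilyl group and a C2' triflate, with the ring A phenol held as a benzyl ether; it is assembled from 3-methoxy-5-methylphenol by two carbamate-directed ortho-metalations and acylation of methyl 2,4-dihydroxy-3,6-dimethylbenzoate.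

Key step: step 8

Remark: locants C1'–C6' refer to ring B (C1' carries the depside carbonyl, C6' the methyl group) and C1–C6 to ring A (C1 carries the methyl ester). The target has no stereocentre. Compounds 18 and 22 are the precursor and the product of the key step. The C1' carbon is carried as an aldehyde through the carbamate-to-triflate exchange, because a free acid next to the N–H carbamate would invite acyl transfer and amide formation.

**Route**

Step 1
Reactants: 1 3-methoxy-5-methylphenol
Product: 2 3-methoxy-5-methylphenyl N-isopropylcarbamate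
Conditions: i-PrNCO, cat. Et3N, CH2Cl2, rt
Reagents that add atoms: isopropyl isocyanate CC(C)N=C=O
Why: Base-catalysed addition of the phenol O–H to the isocyanate (carbamoylation) installs an N-monoalkyl carbamate that serves as the ortho-directing group and later as a base-cleavable phenol mask.

Step 2
Reactants: 2 3-methoxy-5-methylphenyl N-isopropylcarbamate
Product: 6 3-methoxy-5-methyl-2-(trimethylsilyl)phenyl N-isopropylcarbamate, via N-silyl carbamate 3 (not isolated), via C2 aryllithium 4 (not isolated), via N,C-bis(trimethylsilyl) carbamate 5 (not isolated)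
Conditions: TMSOTf, TMEDA, Et2O, 0 °C to rt; n-BuLi, TMEDA, −78 °C; TMSCl, −78 °C to rt; aq. NH4Cl, then cold 1 M HCl wash
Reagents that add atoms: chlorotrimethylsilane C[Si](C)(C)Cl
Why: Directed ortho-metalation of the in situ N-silylated carbamate (Hoppe-type protection of the N–H) should occur at the C–H flanked by the carbamate and methoxy groups, whose directing effects cooperate, and the aryllithium is C-silylated while the N–Si bond is hydrolysed on work-up.

Step 3
Reactants: 6 3-methoxy-5-methyl-2-(trimethylsilyl)phenyl N-isopropylcarbamate; 7 N,N-dimethylformamide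
Product: 11 2-formyl-5-methoxy-3-methyl-6-(trimethylsilyl)phenyl N-isopropylcarbamate, via N-triethylsilyl carbamate 8 (not isolated), via C6 aryllithium 9 (not isolated), via lithium hemiaminal alkoxide 10 (not isolated)
Conditions: Et3SiOTf, TMEDA, Et2O, 0 °C to rt; s-BuLi, TMEDA, −78 °C; DMF, −78 to 0 °C; aq. NH4Cl, then cold 1 M HCl, 0 °C
Reagents that add atoms: N,N-dimethylformamide (7) CN(C)C=O
Why: After in situ N-silylation, here with the bulkier triethylsilyl group that better shields the carbamate carbonyl from s-BuLi, a second directed ortho-metalation should take the only remaining position ortho to the carbamate (the ring methyl has no ortho director for lateral lithiation, and −78 °C suppresses anionic ortho-Fries migration), and formylation of the aryllithium with DMF stops at the stable tetrahedral adduct until the acidic work-up releases the aldehyde and hydrolyses the N–Si bond.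

Step 4
Reactants: 11 2-formyl-5-methoxy-3-methyl-6-(trimethylsilyl)phenyl N-isopropylcarbamate
Product: 13 2-formyl-5-methoxy-3-methyl-6-(trimethylsilyl)phenyl trifluoromethanesulfonate, via salicylaldehyde 12 (not isolated)
Conditions: DBU, Et2NH, MeCN, 40 °C; then PhNTf2, rt
Reagents that add atoms: N-phenylbis(trifluoromethanesulfonimide) O=S(=O)(N(c1ccccc1)S(=O)(=O)C(F)(F)F)C(F)(F)F
Why: E1cB cleavage of the N-monoalkyl carbamate, the carbamoyl unit leaving as the diethylurea, should unmask the phenoxide, which is O-sulfonylated in the same flask by PhNTf2 without touching the neutral aldehyde or the aryl silane.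

Step 5
Reactants: 13 2-formyl-5-methoxy-3-methyl-6-(trimethylsilyl)phenyl trifluoromethanesulfonate
Product: 14 4-methoxy-6-methyl-2-(trifluoromethanesulfonyloxy)-3-(trimethylsilyl)benzoic acid
Conditions: NaClO2, NaH2PO4, 2-methyl-2-butene, t-BuOH/THF/H2O, 0 °C to rt
Reagents that add atoms: sodium chlorite [Na+].[O-]Cl=O
Why: Pinnick oxidation should convert the hindered aryl aldehyde to the acid under buffered, mildly acidic conditions that leave the aryl triflate and aryl silane intact, the alkene scavenging HOCl.

Step 6
Reactants: 14 4-methoxy-6-methyl-2-(trifluoromethanesulfonyloxy)-3-(trimethylsilyl)benzoic acid; 15 methyl 2,4-dihydroxy-3,6-dimethylbenzoate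
Product: 17 methyl 2-hydroxy-4-{[4-methoxy-6-methyl-2-(trifluoromethanesulfonyloxy)-3-(trimethylsilyl)benzoyl]oxy}-3,6-dimethylbenzoate, via acid chloride 16 (not isolated)
Conditions: (COCl)2, cat. DMF, CH2Cl2, 0 °C to rt, evaporate; then 15, Et3N, cat. DMAP, CH2Cl2, 0 °C to rt
Reagents that add atoms: none
Why: Acid chloride formation followed by DMAP-assisted O-acylation (esterification) should acylate only the C4 hydroxyl of ring A, because the C2 hydroxyl is hydrogen-bonded to the ester carbonyl and flanked by two ortho substituents.

Step 7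
Reactants: 17 methyl 2-hydroxy-4-{[4-methoxy-6-methyl-2-(trifluoromethanesulfonyloxy)-3-(trimethylsilyl)benzoyl]oxy}-3,6-dimethylbenzoate
Product: 18 methyl 2-(benzyloxy)-4-{[4-methoxy-6-methyl-2-(trifluoromethanesulfonyloxy)-3-(trimethylsilyl)benzoyl]oxy}-3,6-dimethylbenzoate
Conditions: BnOH, PPh3, DIAD, THF, 0 °C to rt
Reagents that add atoms: benzyl alcohol OCc1ccccc1
Why: Mitsunobu etherification should benzylate the acidic chelated ring A phenol under neutral conditions, avoiding carbonate or hydride bases that could trigger the silyl triflate or attack the depside ester.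

Step 8
Reactants: 18 methyl 2-(benzyloxy)-4-{[4-methoxy-6-methyl-2-(trifluoromethanesulfonyloxy)-3-(trimethylsilyl)benzoyl]oxy}-3,6-dimethylbenzoate; 7 N,N-dimethylformamide
Product: 22 methyl 2-(benzyloxy)-4-[(3-formyl-2-hydroxy-4-methoxy-6-methylbenzoyl)oxy]-3,6-dimethylbenzoate, via aryne 19 (not isolated), via benzoxete 20 (not isolated), via ortho-quinone methide 21 (not isolated)
Conditions: CsF, anhydrous DMF (solvent), rt, slow addition of 18; then H2O, rt
Reagents that add atoms: N,N-dimethylformamide (7) CN(C)C=O; water O
Why: Fluoride attacks silicon and the C2' triflate departs to unveil aryne 19; the formamide oxygen then adds to C2' and the emerging C3' carbanion collapses onto the iminium carbon (formal [2+2], 4-exo-trig closure) to give benzoxete 20, whose four-membered ring is only transient because 4π electrocyclic opening delivers ortho-quinone methide 21, which water converts to the C2' phenol and C3' aldehyde with loss of dimethylamine. The closest known reaction type is the insertion of arynes into the C=O bond of formamides followed by hydrolysis to salicylaldehydes, which is regioselective for 3-alkoxyarynes. No stereocentre is formed. The selectivity required is the orientation of addition: the σ-withdrawing C4' methoxy group distorts the aryne so that C2' is the flatter, more electrophilic terminus and negative charge develops at C3' beside oxygen, whereas the C1' acyl carbon is a much weaker inductive substituent. Both aryne termini carry one ortho neighbour, so sterics should not bias the outcome. The benzyl ether on ring A removes the only acidic O–H that could protonate the C3' anion or O-arylate the aryne, and slow addition keeps the aryne dilute in a large excess of DMF.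

Step 9
Reactants: 22 methyl 2-(benzyloxy)-4-[(3-formyl-2-hydroxy-4-methoxy-6-methylbenzoyl)oxy]-3,6-dimethylbenzoate
Product: 23 3-{[3-(benzyloxy)-4-(methoxycarbonyl)-2,5-dimethylphenoxy]carbonyl}-2-hydroxy-6-methoxy-4-methylbenzoic acid
Conditions: NaClO2, NaH2PO4, 2-methyl-2-butene (large excess), t-BuOH/THF/H2O, 0 °C to rt
Reagents that add atoms: sodium chlorite [Na+].[O-]Cl=O
Why: Pinnick oxidation should take the salicylaldehyde to the salicylic acid while the excess alkene intercepts HOCl before it can chlorinate the electron-rich C5' position, the depside ester and benzyl ether being inert.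

Step 10
Reactants: 23 3-{[3-(benzyloxy)-4-(methoxycarbonyl)-2,5-dimethylphenoxy]carbonyl}-2-hydroxy-6-methoxy-4-methylbenzoic acid
Product: 24 3-{[3-hydroxy-4-(methoxycarbonyl)-2,5-dimethylphenoxy]carbonyl}-2-hydroxy-6-methoxy-4-methylbenzoic acid (CNP0265145.0)
Conditions: H2 (1 atm), Pd/C, EtOAc, rt
Reagents that add atoms: none
Why: Catalytic hydrogenolysis should cleave the benzyl aryl ether selectively, since the aryl ester, methyl ester and carboxylic acid are not reduced under these conditions.

**Compound list**

1 | 3-methoxy-5-methylphenol | COc1cc(C)cc(O)c1 | starting material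
2 | 3-methoxy-5-methylphenyl N-isopropylcarbamate | COc1cc(C)cc(OC(=O)NC(C)C)c1 | intermediate
3 | 3-methoxy-5-methylphenyl N-isopropyl-N-(trimethylsilyl)carbamate (formed in the flask) | COc1cc(C)cc(OC(=O)N(C(C)C)[Si](C)(C)C)c1 | intermediate
4 | C2 aryllithium of 3, lithium between the carbamate and methoxy groups (formed in the flask) | COc1cc(C)cc(OC(=O)N(C(C)C)[Si](C)(C)C)c1[Li] | intermediate
5 | 3-methoxy-5-methyl-2-(trimethylsilyl)phenyl N-isopropyl-N-(trimethylsilyl)carbamate (formed in the flask) | COc1cc(C)cc(OC(=O)N(C(C)C)[Si](C)(C)C)c1[Si](C)(C)C | intermediate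
6 | 3-methoxy-5-methyl-2-(trimethylsilyl)phenyl N-isopropylcarbamate | COc1cc(C)cc(OC(=O)NC(C)C)c1[Si](C)(C)C | intermediate
7 | N,N-dimethylformamide | CN(C)C=O | starting material
8 | 3-methoxy-5-methyl-2-(trimethylsilyl)phenyl N-isopropyl-N-(triethylsilyl)carbamate (formed in the flask) | COc1cc(C)cc(OC(=O)N(C(C)C)[Si](CC)(CC)CC)c1[Si](C)(C)C | intermediate
9 | C6 aryllithium of 8, lithium between the carbamate and ring methyl groups (formed in the flask) | COc1cc(C)c([Li])c(OC(=O)N(C(C)C)[Si](CC)(CC)CC)c1[Si](C)(C)C | intermediate
10 | lithium hemiaminal alkoxide from 9 and DMF, racemic (formed in the flask) | COc1cc(C)c(C(O[Li])N(C)C)c(OC(=O)N(C(C)C)[Si](CC)(CC)CC)c1[Si](C)(C)C | intermediate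
11 | 2-formyl-5-methoxy-3-methyl-6-(trimethylsilyl)phenyl N-isopropylcarbamate | COc1cc(C)c(C=O)c(OC(=O)NC(C)C)c1[Si](C)(C)C | intermediate
12 | 2-hydroxy-4-methoxy-6-methyl-3-(trimethylsilyl)benzaldehyde (present in the flask as its DBU-H phenoxide) | COc1cc(C)c(C=O)c(O)c1[Si](C)(C)C | intermediate
13 | 2-formyl-5-methoxy-3-methyl-6-(trimethylsilyl)phenyl trifluoromethanesulfonate | COc1cc(C)c(C=O)c(OS(=O)(=O)C(F)(F)F)c1[Si](C)(C)C | intermediate
14 | 4-methoxy-6-methyl-2-(trifluoromethanesulfonyloxy)-3-(trimethylsilyl)benzoic acid | COc1cc(C)c(C(=O)O)c(OS(=O)(=O)C(F)(F)F)c1[Si](C)(C)C | intermediate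
15 | methyl 2,4-dihydroxy-3,6-dimethylbenzoate | COC(=O)c1c(C)cc(O)c(C)c1O | starting material
16 | 4-methoxy-6-methyl-2-(trifluoromethanesulfonyloxy)-3-(trimethylsilyl)benzoyl chloride (formed in the flask) | COc1cc(C)c(C(=O)Cl)c(OS(=O)(=O)C(F)(F)F)c1[Si](C)(C)C | intermediate
17 | methyl 2-hydroxy-4-{[4-methoxy-6-methyl-2-(trifluoromethanesulfonyloxy)-3-(trimethylsilyl)benzoyl]oxy}-3,6-dimethylbenzoate | COC(=O)c1c(C)cc(OC(=O)c2c(C)cc(OC)c([Si](C)(C)C)c2OS(=O)(=O)C(F)(F)F)c(C)c1O | intermediate
18 | methyl 2-(benzyloxy)-4-{[4-methoxy-6-methyl-2-(trifluoromethanesulfonyloxy)-3-(trimethylsilyl)benzoyl]oxy}-3,6-dimethylbenzoate (aryne precursor) | COC(=O)c1c(C)cc(OC(=O)c2c(C)cc(OC)c([Si](C)(C)C)c2OS(=O)(=O)C(F)(F)F)c(C)c1OCc1ccccc1 | intermediate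
19 | ring B C2'–C3' aryne of the benzyl-protected depside (formed in the flask) | COC(=O)c1c(C)cc(OC(=O)C2=C(C)C=C(OC)C#C2)c(C)c1OCc1ccccc1 | intermediate
20 | 2-(dimethylamino)-2H-benzoxete fused at C2'–C3' of ring B, oxygen on C2', racemic (formed in the flask) | COC(=O)c1c(C)cc(OC(=O)c2c(C)cc(OC)c3C(N(C)C)Oc23)c(C)c1OCc1ccccc1 | intermediate
21 | ortho-quinone methide with C2' carbonyl and C3' exocyclic (dimethylamino)methylidene, alkene geometry not defined (formed in the flask) | COC(=O)c1c(C)cc(OC(=O)C2=C(C)C=C(OC)C(=CN(C)C)C2=O)c(C)c1OCc1ccccc1 | intermediate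
22 | methyl 2-(benzyloxy)-4-[(3-formyl-2-hydroxy-4-methoxy-6-methylbenzoyl)oxy]-3,6-dimethylbenzoate | COC(=O)c1c(C)cc(OC(=O)c2c(C)cc(OC)c(C=O)c2O)c(C)c1OCc1ccccc1 | intermediate
23 | 3-{[3-(benzyloxy)-4-(methoxycarbonyl)-2,5-dimethylphenoxy]carbonyl}-2-hydroxy-6-methoxy-4-methylbenzoic acid | COC(=O)c1c(C)cc(OC(=O)c2c(C)cc(OC)c(C(=O)O)c2O)c(C)c1OCc1ccccc1 | intermediate
24 | 3-{[3-hydroxy-4-(methoxycarbonyl)-2,5-dimethylphenoxy]carbonyl}-2-hydroxy-6-methoxy-4-methylbenzoic acid (CNP0265145.0, achiral) | COC(=O)c1c(C)cc(OC(=O)c2c(C)cc(OC)c(C(=O)O)c2O)c(C)c1O | target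

**Step count**

Total steps: 10. Longest linear sequence: 10 steps (1 to 24); compound 15 enters at step 6 without prior steps.

**Steps most likely to fail**

Step 8. The C3' aryl anion may be protonated before it closes onto the iminium carbon, or the liberated phenoxide may be consumed by further aryne, so that little salicylaldehyde results. The fallback forms the C–O and C–C bonds in separate operations. Setting out from 18, the same aryne 19 is generated with CsF in MeCN in the presence of acetic acid. O–H insertion of the acid, a general aryne reaction that follows the same methoxy-controlled orientation, should give the C2' acetate with hydrogen at C3', methyl 4-[(2-acetoxy-4-methoxy-6-methylbenzoyl)oxy]-2-(benzyloxy)-3,6-dimethylbenzoate F1. Ammonolysis of the unhindered aryl acetate (NH3, MeOH, 0 °C) should then give the phenol methyl 2-(benzyloxy)-4-[(2-hydroxy-4-methoxy-6-methylbenzoyl)oxy]-3,6-dimethylbenzoate F2. Magnesium-mediated ortho-formylation (MgCl2, Et3N, paraformaldehyde, MeCN, reflux) can only occur at C3', the single free position ortho to the phenol, and returns to the route at 22.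

Step 3. Deprotonation may take place at a silyl methyl or at the ring methyl group in place of the ring C–H, or the aryllithium may undergo anionic ortho-Fries carbamoyl migration before it is formylated. The fallback introduces the C1' carbon by electrophilic ortho-formylation of the phenol and not by lithiation. Setting out from 6, the carbamate is cleaved (DBU, Et2NH, MeCN, 40 °C, aqueous work-up) to 3-methoxy-5-methyl-2-(trimethylsilyl)phenol F3. Formylation with MgCl2, Et3N and paraformaldehyde is directed to the only unsubstituted ortho position, because the silyl group blocks the other, and should give 12, now isolated. Triflation with PhNTf2 and DBU, as in the second half of step 4, returns to the route at 13.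

Step 7. The hindered, hydrogen-bonded phenol may alkylate sluggishly, and forcing the reaction risks loss of the silyl triflate or transesterification of the depside. The fallback places the benzyl group on ring A before the sensitive ring B acid is attached. Setting out from 15, selective allylation of the non-chelated C4 hydroxyl (allyl bromide, K2CO3, acetone) should give methyl 4-(allyloxy)-2-hydroxy-3,6-dimethylbenzoate F4. Benzylation of the remaining phenol (BnBr, K2CO3, DMF, 60 °C) gives methyl 4-(allyloxy)-2-(benzyloxy)-3,6-dimethylbenzoate F5. Deallylation with Pd(PPh3)4 (zerovalent palladium) and morpholine in THF gives methyl 2-(benzyloxy)-4-hydroxy-3,6-dimethylbenzoate F6. Acylation of F6 with acid chloride 16 (Et3N, cat. DMAP, CH2Cl2) returns to the route at 18 directly, bypassing 17.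

**Further compounds**

F1 | step 8 | methyl 4-[(2-acetoxy-4-methoxy-6-methylbenzoyl)oxy]-2-(benzyloxy)-3,6-dimethylbenzoate | COC(=O)c1c(C)cc(OC(=O)c2c(C)cc(OC)cc2OC(C)=O)c(C)c1OCc1ccccc1
F2 | step 8 | methyl 2-(benzyloxy)-4-[(2-hydroxy-4-methoxy-6-methylbenzoyl)oxy]-3,6-dimethylbenzoate | COC(=O)c1c(C)cc(OC(=O)c2c(C)cc(OC)cc2O)c(C)c1OCc1ccccc1
F3 | step 3 | 3-methoxy-5-methyl-2-(trimethylsilyl)phenol | COc1cc(C)cc(O)c1[Si](C)(C)C
F4 | step 7 | methyl 4-(allyloxy)-2-hydroxy-3,6-dimethylbenzoate | COC(=O)c1c(C)cc(OCC=C)c(C)c1O
F5 | step 7 | methyl 4-(allyloxy)-2-(benzyloxy)-3,6-dimethylbenzoate | COC(=O)c1c(C)cc(OCC=C)c(C)c1OCc1ccccc1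
F6 | step 7 | methyl 2-(benzyloxy)-4-hydroxy-3,6-dimethylbenzoate | COC(=O)c1c(C)cc(O)c(C)c1OCc1ccccc1
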